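**Retrosynthetic overview**

1. Locants: unprimed = formyl-bearing dihydrobenzofuran (O1, C2, C3, C3a–C7a); primed = central dihydrobenzofuran carrying the resorcinol ring. The five phenols are carried as benzyl ethers; the C3'–resorcinol bond and the C3–C4' bond are each cut by decarboxylative arylation of a trans-2-aryl-2,3-dihydrobenzofuran-3-carboxylic acid.
2. Each such acid is traced to a (2R)-flavanone by oxidative ring contraction: the aromatic carbon C4a of the pyranone shifts from C4 to C3, which forms the C3a'–C3' bond of the central unit (and C3a–C3 of the other) and turns C4 out of the ring as a carboxyl group.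
3. Enabling feature: the central ring O1'–C2'–C3'–C3a'–C7a' is a 5,7-dioxygenated flavanone (O1–C2(aryl)–C3–C4–C4a) less one ring carbon. C3a' lies para to the C6' oxygen and ortho to O1', so it is an electron-rich migrating terminus; C2' already carries the 4-oxyphenyl group and the configuration that is relayed to C3'; the C3' aryl group sits where the extruded C4 carboxyl group can be replaced.
4. Both flavanones come from chromones by asymmetric conjugate addition of one arylboronic acid. Ring order: two bought pyranone rings, contracted to the central dihydrofuran ring (step 4) and to the formyl-bearing dihydrofuran ring (step 6); no other ring is formed.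

Key step: step 4

Assumption: (S)-t-BuPyOx is taken to induce the (2R) configuration on chromones, the same sense as on cyclic enones; if the opposite sense is found, the (R)-ligand is to be used in steps 3 and 5.

**Route**

Step 1
Reactants: 1 5,7-dihydroxy-4H-chromen-4-one
Product: 2 7-(benzyloxy)-5-hydroxy-4H-chromen-4-one
Conditions: BnBr (1.05 equiv), K2CO3, acetone, reflux
Reagents that add atoms: benzyl bromide, BrCc1ccccc1
Why: Williamson ether synthesis; the 5-OH is hydrogen-bonded to the C4 carbonyl and much less nucleophilic, so benzylation should occur at O7 only.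

Step 2
Reactants: 2 7-(benzyloxy)-5-hydroxy-4H-chromen-4-one
Product: 3 7-(benzyloxy)-4-oxo-4H-chromen-5-yl trifluoromethanesulfonate
Conditions: Tf2O, pyridine, CH2Cl2, 0 °C to rt
Reagents that add atoms: trifluoromethanesulfonic anhydride, O=S(=O)(OS(=O)(=O)C(F)(F)F)C(F)(F)F
Why: O-sulfonylation (triflation) of the remaining phenol turns O5 into the later cross-coupling handle and leaves the benzyl ether and the pyranone untouched.

Step 3
Reactants: 3 7-(benzyloxy)-4-oxo-4H-chromen-5-yl trifluoromethanesulfonate; 4 [4-(benzyloxy)phenyl]boronic acid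
Product: 5 (2R)-7-(benzyloxy)-2-[4-(benzyloxy)phenyl]-4-oxo-3,4-dihydro-2H-chromen-5-yl trifluoromethanesulfonate
Conditions: Pd(OCOCF3)2 (5 mol%), (S)-t-BuPyOx (6 mol%), NH4PF6 (30 mol%), H2O (5 equiv), ClCH2CH2Cl, 60 °C
Reagents that add atoms: none
Why: Divalent-palladium-catalysed asymmetric conjugate addition of an arylboronic acid to a chromone (transmetalation, face-selective insertion of C2=C3 into aryl–Pd under control of the chiral pyridine–oxazoline ligand, protonolysis) should set C2 as (R), and the aryl triflate should survive because no zerovalent palladium–phosphine species is present.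

Step 4
Reactants: 5 (2R)-7-(benzyloxy)-2-[4-(benzyloxy)phenyl]-4-oxo-3,4-dihydro-2H-chromen-5-yl trifluoromethanesulfonate
Product: 8 methyl (2R,3R)-6-(benzyloxy)-2-[4-(benzyloxy)phenyl]-4-{[(trifluoromethyl)sulfonyl]oxy}-2,3-dihydro-1-benzofuran-3-carboxylate, via methyl enol ether 6 (not isolated), via trans C3 iodane 7 (not isolated)
Conditions: PhI(OAc)2 (1.2 equiv), conc. H2SO4 (1.5 equiv), HC(OMe)3, 0 °C to rt
Reagents that add atoms: trimethyl orthoformate, COC(OC)OC
Why: Acid and trimethyl orthoformate turn the C4 ketone into methyl enol ether 6; the trivalent iodine electrophile attacks C3 on the face away from the C2 aryl group and methanol caps C4, giving iodane 7 whose equatorial C3–I bond is antiperiplanar to the C4–C4a ring bond; the aromatic carbon C4a then shifts from C4 to C3 with loss of iodobenzene, and the C4 dimethoxycarbenium ion collapses to the methyl ester. The closest known reaction type is the oxidative ring contraction of flavanones to trans-2-aryl-2,3-dihydrobenzofuran-3-carboxylates by trivalent iodine reagents (or thallium trinitrate) in orthoformate, which is documented for optically active flavanones. The dihydrofuran ring is closed by ring contraction and not by an end-to-end cyclisation: C4a bridges C4 and C3 in a phenonium-type (spiro three-membered) transition state, the new C3a'–C3' bond forms by backside displacement at C3 while the C4–C4a bond breaks, and C4 leaves the ring as the carboxyl carbon. The new stereocentre C3' is controlled by C2': iodination anti to the C2 aryl group followed by migration with inversion at C3 should place the ester trans to that aryl group (2R,3R), which is also the more stable arrangement; this centre passes through a planar radical in step 11 and is then set again under the same control. The step needs migration of C4a in preference to migration of the C2 aryl group (isoflavone), to dehydrogenation (flavone) and to opening of the pyranone ring (loss of C2 configuration): C4a is para to the C7 benzyloxy group and ortho to O1 and so is the most electron-rich migrating terminus, the trans-diequatorial iodane aligns only the C4–C4a bond with the leaving group, and the ketone stays masked as enol ether or ketal, which blocks retro-oxa-Michael opening; the aryl triflate and benzyl ethers are inert to the acid and the oxidant.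

Step 5
Reactants: 9 6-bromo-4H-chromen-4-one; 4 [4-(benzyloxy)phenyl]boronic acid
Product: 10 (2R)-2-[4-(benzyloxy)phenyl]-6-bromo-2,3-dihydro-4H-chromen-4-one
Conditions: Pd(OCOCF3)2 (5 mol%), (S)-t-BuPyOx (6 mol%), NH4PF6 (30 mol%), H2O (5 equiv), ClCH2CH2Cl, 60 °C
Reagents that add atoms: none
Why: The same divalent-palladium-catalysed asymmetric conjugate addition as in step 3 should set C2 as (R) under ligand control, the aryl bromide being inert in the absence of zerovalent palladium–phosphine species.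

Step 6
Reactants: 10 (2R)-2-[4-(benzyloxy)phenyl]-6-bromo-2,3-dihydro-4H-chromen-4-one
Product: 13 methyl (2R,3R)-2-[4-(benzyloxy)phenyl]-5-bromo-2,3-dihydro-1-benzofuran-3-carboxylate, via methyl enol ether 11 (not isolated), via trans C3 iodane 12 (not isolated)
Conditions: PhI(OAc)2 (1.2 equiv), conc. H2SO4 (1.5 equiv), HC(OMe)3, 0 °C to rt
Reagents that add atoms: trimethyl orthoformate, COC(OC)OC
Why: The same oxidative 1,2-aryl-shift ring contraction of a flavanone as in step 4, with C4a activated by the ortho ring oxygen; iodination anti to the C2 aryl group and migration with inversion should give the trans ester.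

Step 7
Reactants: 13 methyl (2R,3R)-2-[4-(benzyloxy)phenyl]-5-bromo-2,3-dihydro-1-benzofuran-3-carboxylate
Product: 14 methyl (2R,3R)-2-[4-(benzyloxy)phenyl]-5-formyl-2,3-dihydro-1-benzofuran-3-carboxylate
Conditions: Pd(OAc)2 (1 mol%), n-BuPAd2 (3 mol%), CO/H2 (1:1, 5 bar), TMEDA (0.75 equiv), toluene, 100 °C
Reagents that add atoms: carbon monoxide, [C-]#[O+]
Why: Palladium-catalysed reductive carbonylation (formylation) of an aryl bromide (oxidative addition, CO insertion, hydrogenolysis of the acyl–palladium bond) should leave the ester, the benzyl ether and both stereocentres untouched.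

Step 8
Reactants: 14 methyl (2R,3R)-2-[4-(benzyloxy)phenyl]-5-formyl-2,3-dihydro-1-benzofuran-3-carboxylate
Product: 15 (2R,3R)-2-[4-(benzyloxy)phenyl]-5-formyl-2,3-dihydro-1-benzofuran-3-carboxylic acid
Conditions: Me3SnOH (3 equiv), ClCH2CH2Cl, 80 °C; then 1 M HCl
Reagents that add atoms: trimethyltin hydroxide, C[Sn](C)(C)O
Why: Near-neutral methyl ester hydrolysis with trimethyltin hydroxide should free the acid without enolising C3 (no ring opening by β-elimination of the phenoxide) and without touching the aldehyde.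

Step 9
Reactants: 15 (2R,3R)-2-[4-(benzyloxy)phenyl]-5-formyl-2,3-dihydro-1-benzofuran-3-carboxylic acid; 8 methyl (2R,3R)-6-(benzyloxy)-2-[4-(benzyloxy)phenyl]-4-{[(trifluoromethyl)sulfonyl]oxy}-2,3-dihydro-1-benzofuran-3-carboxylate
Product: 16 methyl (2R,3R)-6-(benzyloxy)-2-[4-(benzyloxy)phenyl]-4-{(2R,3R)-2-[4-(benzyloxy)phenyl]-5-formyl-2,3-dihydro-1-benzofuran-3-yl}-2,3-dihydro-1-benzofuran-3-carboxylate
Conditions: Ir[dF(CF3)ppy]2(dtbbpy)PF6 (1 mol%), NiCl2(dme) (10 mol%), dtbbpy (15 mol%), Cs2CO3 (1.5 equiv), DMF, blue LEDs, rt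
Reagents that add atoms: none
Why: Metallaphotoredox decarboxylative arylation: the carboxylate of 15 is oxidised by the excited photocatalyst and loses CO2, and the planar C3 benzylic radical is captured by the aryl–nickel species from oxidative addition of zerovalent nickel into the C4'–OTf bond, reductive elimination being expected on the face anti to the C2 aryl group to give the trans (2R,3R) unit.

Step 10
Reactants: 16 methyl (2R,3R)-6-(benzyloxy)-2-[4-(benzyloxy)phenyl]-4-{(2R,3R)-2-[4-(benzyloxy)phenyl]-5-formyl-2,3-dihydro-1-benzofuran-3-yl}-2,3-dihydro-1-benzofuran-3-carboxylate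
Product: 17 (2R,3R)-6-(benzyloxy)-2-[4-(benzyloxy)phenyl]-4-{(2R,3R)-2-[4-(benzyloxy)phenyl]-5-formyl-2,3-dihydro-1-benzofuran-3-yl}-2,3-dihydro-1-benzofuran-3-carboxylic acid
Conditions: Me3SnOH (5 equiv), ClCH2CH2Cl, 80 °C; then 1 M HCl
Reagents that add atoms: trimethyltin hydroxide, C[Sn](C)(C)O
Why: The same near-neutral trimethyltin hydroxide ester hydrolysis as in step 8, which tolerates hindered methyl esters and should leave the aldehyde and all four stereocentres untouched.

Step 11
Reactants: 17 (2R,3R)-6-(benzyloxy)-2-[4-(benzyloxy)phenyl]-4-{(2R,3R)-2-[4-(benzyloxy)phenyl]-5-formyl-2,3-dihydro-1-benzofuran-3-yl}-2,3-dihydro-1-benzofuran-3-carboxylic acid; 18 1,3-bis(benzyloxy)-5-bromobenzene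
Product: 19 (2R,3R)-3-{(2R,3R)-6-(benzyloxy)-2-[4-(benzyloxy)phenyl]-3-[3,5-bis(benzyloxy)phenyl]-2,3-dihydro-1-benzofuran-4-yl}-2-[4-(benzyloxy)phenyl]-2,3-dihydro-1-benzofuran-5-carbaldehyde
Conditions: Ir[dF(CF3)ppy]2(dtbbpy)PF6 (1 mol%), NiCl2(dme) (10 mol%), dtbbpy (15 mol%), Cs2CO3 (1.5 equiv), DMF, blue LEDs, rt
Reagents that add atoms: none
Why: The same metallaphotoredox decarboxylative arylation as in step 9; the planar C3' benzylic radical should be arylated by the aryl–nickel species on the face anti to the C2' aryl group, which sets C3' as the trans (2'R,3'R) centre.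

Step 12
Reactants: 19 (2R,3R)-3-{(2R,3R)-6-(benzyloxy)-2-[4-(benzyloxy)phenyl]-3-[3,5-bis(benzyloxy)phenyl]-2,3-dihydro-1-benzofuran-4-yl}-2-[4-(benzyloxy)phenyl]-2,3-dihydro-1-benzofuran-5-carbaldehyde
Product: 20 (2R,3R)-3-[(2R,3R)-3-(3,5-dihydroxyphenyl)-6-hydroxy-2-(4-hydroxyphenyl)-2,3-dihydro-1-benzofuran-4-yl]-2-(4-hydroxyphenyl)-2,3-dihydro-1-benzofuran-5-carbaldehyde
Conditions: BCl3 (15 equiv), C6HMe5 (15 equiv), CH2Cl2, −78 °C to −40 °C; MeOH quench
Reagents that add atoms: none
Why: Lewis-acid cleavage of aryl benzyl ethers with BCl3, the benzyl cations being trapped by pentamethylbenzene (Friedel–Crafts alkylation); low temperature and the absence of hydrogen should preserve the aldehyde and the benzylic C2–O bonds of both dihydrobenzofurans.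

**Compound list**

1 | 5,7-dihydroxy-4H-chromen-4-one | O=c1ccoc2cc(O)cc(O)c12 | starting material
2 | 7-(benzyloxy)-5-hydroxy-4H-chromen-4-one | O=c1ccoc2cc(OCc3ccccc3)cc(O)c12 | intermediate
3 | 7-(benzyloxy)-4-oxo-4H-chromen-5-yl trifluoromethanesulfonate | O=c1ccoc2cc(OCc3ccccc3)cc(OS(=O)(=O)C(F)(F)F)c12 | intermediate
4 | [4-(benzyloxy)phenyl]boronic acid | OB(O)c1ccc(OCc2ccccc2)cc1 | starting material
5 | (2R)-7-(benzyloxy)-2-[4-(benzyloxy)phenyl]-4-oxo-3,4-dihydro-2H-chromen-5-yl trifluoromethanesulfonate | O=C1C[C@H](c2ccc(OCc3ccccc3)cc2)Oc2cc(OCc3ccccc3)cc(OS(=O)(=O)C(F)(F)F)c12 | intermediate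
6 | (2R)-7-(benzyloxy)-2-[4-(benzyloxy)phenyl]-4-methoxy-2H-chromen-5-yl trifluoromethanesulfonate (methyl enol ether) | COC1=C[C@H](c2ccc(OCc3ccccc3)cc2)Oc2cc(OCc3ccccc3)cc(OS(=O)(=O)C(F)(F)F)c12 | intermediate
7 | 2,3-trans-3-[acetoxy(phenyl)-λ3-iodanyl]-7-(benzyloxy)-2-[4-(benzyloxy)phenyl]-4,4-dimethoxy-3,4-dihydro-2H-chromen-5-yl trifluoromethanesulfonate (C2 as in 5) | COC1(OC)[C@@H](I(OC(C)=O)c2ccccc2)[C@H](c2ccc(OCc3ccccc3)cc2)Oc2cc(OCc3ccccc3)cc(OS(=O)(=O)C(F)(F)F)c12 | intermediate
8 | methyl (2R,3R)-6-(benzyloxy)-2-[4-(benzyloxy)phenyl]-4-{[(trifluoromethyl)sulfonyl]oxy}-2,3-dihydro-1-benzofuran-3-carboxylate | FC(F)(F)S(=O)(=O)Oc1cc(OCc2ccccc2)cc2c1[C@@H](C(=O)OC)[C@H](c1ccc(OCc3ccccc3)cc1)O2 | intermediate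
9 | 6-bromo-4H-chromen-4-one | O=c1ccoc2ccc(Br)cc12 | starting material
10 | (2R)-2-[4-(benzyloxy)phenyl]-6-bromo-2,3-dihydro-4H-chromen-4-one | O=C1C[C@H](c2ccc(OCc3ccccc3)cc2)Oc2ccc(Br)cc12 | intermediate
11 | (2R)-2-[4-(benzyloxy)phenyl]-6-bromo-4-methoxy-2H-chromene (methyl enol ether) | COC1=C[C@H](c2ccc(OCc3ccccc3)cc2)Oc2ccc(Br)cc12 | intermediate
12 | 2,3-trans-3-[acetoxy(phenyl)-λ3-iodanyl]-2-[4-(benzyloxy)phenyl]-6-bromo-4,4-dimethoxy-3,4-dihydro-2H-chromene (C2 as in 10) | COC1(OC)[C@@H](I(OC(C)=O)c2ccccc2)[C@H](c2ccc(OCc3ccccc3)cc2)Oc2ccc(Br)cc12 | intermediate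
13 | methyl (2R,3R)-2-[4-(benzyloxy)phenyl]-5-bromo-2,3-dihydro-1-benzofuran-3-carboxylate | Brc1ccc2c(c1)[C@@H](C(=O)OC)[C@H](c1ccc(OCc3ccccc3)cc1)O2 | intermediate
14 | methyl (2R,3R)-2-[4-(benzyloxy)phenyl]-5-formyl-2,3-dihydro-1-benzofuran-3-carboxylate | O=Cc1ccc2c(c1)[C@@H](C(=O)OC)[C@H](c1ccc(OCc3ccccc3)cc1)O2 | intermediate
15 | (2R,3R)-2-[4-(benzyloxy)phenyl]-5-formyl-2,3-dihydro-1-benzofuran-3-carboxylic acid | O=Cc1ccc2c(c1)[C@@H](C(=O)O)[C@H](c1ccc(OCc3ccccc3)cc1)O2 | intermediate
16 | methyl (2R,3R)-6-(benzyloxy)-2-[4-(benzyloxy)phenyl]-4-{(2R,3R)-2-[4-(benzyloxy)phenyl]-5-formyl-2,3-dihydro-1-benzofuran-3-yl}-2,3-dihydro-1-benzofuran-3-carboxylate | O=Cc1ccc2c(c1)[C@@H](c1cc(OCc3ccccc3)cc3c1[C@@H](C(=O)OC)[C@H](c1ccc(OCc4ccccc4)cc1)O3)[C@H](c1ccc(OCc3ccccc3)cc1)O2 | intermediate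
17 | (2R,3R)-6-(benzyloxy)-2-[4-(benzyloxy)phenyl]-4-{(2R,3R)-2-[4-(benzyloxy)phenyl]-5-formyl-2,3-dihydro-1-benzofuran-3-yl}-2,3-dihydro-1-benzofuran-3-carboxylic acid | O=Cc1ccc2c(c1)[C@@H](c1cc(OCc3ccccc3)cc3c1[C@@H](C(=O)O)[C@H](c1ccc(OCc4ccccc4)cc1)O3)[C@H](c1ccc(OCc3ccccc3)cc1)O2 | intermediate
18 | 1,3-bis(benzyloxy)-5-bromobenzene | Brc1cc(OCc2ccccc2)cc(OCc2ccccc2)c1 | starting material
19 | (2R,3R)-3-{(2R,3R)-6-(benzyloxy)-2-[4-(benzyloxy)phenyl]-3-[3,5-bis(benzyloxy)phenyl]-2,3-dihydro-1-benzofuran-4-yl}-2-[4-(benzyloxy)phenyl]-2,3-dihydro-1-benzofuran-5-carbaldehyde | O=Cc1ccc2c(c1)[C@@H](c1cc(OCc3ccccc3)cc3c1[C@@H](c1cc(OCc4ccccc4)cc(OCc4ccccc4)c1)[C@H](c1ccc(OCc4ccccc4)cc1)O3)[C@H](c1ccc(OCc3ccccc3)cc1)O2 | intermediate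
20 | (2R,3R)-3-[(2R,3R)-3-(3,5-dihydroxyphenyl)-6-hydroxy-2-(4-hydroxyphenyl)-2,3-dihydro-1-benzofuran-4-yl]-2-(4-hydroxyphenyl)-2,3-dihydro-1-benzofuran-5-carbaldehyde | O=Cc1ccc2c(c1)[C@@H](c1cc(O)cc3c1[C@@H](c1cc(O)cc(O)c1)[C@H](c1ccc(O)cc1)O3)[C@H](c1ccc(O)cc1)O2 | target

**Count**

Total step count: 12. Longest linear sequence: 8 steps (steps 1–4 and 9–12; equally steps 5–8 and 9–12).

**Steps most likely to fail**

Step 9. Oxidative addition of zerovalent nickel into the hindered, electron-rich C4' triflate may be slow, so the C3 benzylic radical could be lost to dimerisation or hydrogen abstraction, and capture anti to the C2 aryl group may be incomplete. The fallback sets out from 15 and 8 and uses a thermal two-electron transmetalation manifold. Acid 15 is esterified with N-hydroxyphthalimide (DIC, DMAP, CH2Cl2) to the 1,3-dioxoisoindolin-2-yl ester of 15 F1. Triflate 8 is borylated (Pd(OAc)2, XPhos, B2(OH)4, KOAc, EtOH, 80 °C) to the C4' boronic acid F2. The two are joined by nickel-catalysed decarboxylative Suzuki-type coupling (NiCl2·6H2O, bathophenanthroline, Et3N, dioxane/DMF, 75 °C), which comes back to the route at 16.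

Step 11. The C3' radical is flanked by the C2' aryl group and the C4' substituent, so its capture by aryl–nickel may be outrun by hydrogen abstraction (protodecarboxylation) or by β-scission of the C2'–O bond. The fallback sets out from 17. The acid is converted (N-hydroxyphthalimide, DIC, DMAP) into the 1,3-dioxoisoindolin-2-yl ester of 17 F3. This is coupled with [3,5-bis(benzyloxy)phenyl]zinc chloride F4 (from 18: Mg, LiCl, THF; then ZnCl2) under NiCl2(dme)/dtbbpy in THF/DMF at rt (decarboxylative Negishi-type arylation), which comes back at 19.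

Step 4. Migration of the C2 aryl group, dehydrogenation to the flavone, oxidation of the electron-rich benzyloxy rings, or acid-mediated opening of the pyranone ring with loss of C2 configuration may compete with the desired shift of C4a. The fallback sets out from 5 and makes the same C3a'–C3' bond by Wolff rearrangement. Trifluoroacetylation (LiHMDS, CF3CO2CH2CF3, THF, −78 °C) gives the 3-trifluoroacetyl flavanone F5. Deacylative Regitz diazo transfer (MsN3, Et3N, H2O, MeCN) gives the 3-diazo flavanone F6. Photolysis (365 nm, MeOH, rt) contracts the ring through the ketene to the methyl ester, expected as a mixture of 8 and its cis (2R,3S) epimer F7. Treatment with DBU in toluene equilibrates F7 to the trans ester, which comes back at 8.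

**Further compounds**

F1 | step 9 | 1,3-dioxoisoindolin-2-yl (2R,3R)-2-[4-(benzyloxy)phenyl]-5-formyl-2,3-dihydro-1-benzofuran-3-carboxylate | O=Cc1ccc2c(c1)[C@@H](C(=O)ON1C(=O)c3ccccc3C1=O)[C@H](c1ccc(OCc3ccccc3)cc1)O2
F2 | step 9 | [(2R,3R)-6-(benzyloxy)-2-[4-(benzyloxy)phenyl]-3-(methoxycarbonyl)-2,3-dihydro-1-benzofuran-4-yl]boronic acid | OB(O)c1cc(OCc2ccccc2)cc2c1[C@@H](C(=O)OC)[C@H](c1ccc(OCc3ccccc3)cc1)O2
F3 | step 11 | 1,3-dioxoisoindolin-2-yl (2R,3R)-6-(benzyloxy)-2-[4-(benzyloxy)phenyl]-4-{(2R,3R)-2-[4-(benzyloxy)phenyl]-5-formyl-2,3-dihydro-1-benzofuran-3-yl}-2,3-dihydro-1-benzofuran-3-carboxylate | O=Cc1ccc2c(c1)[C@@H](c1cc(OCc3ccccc3)cc3c1[C@@H](C(=O)ON1C(=O)c4ccccc4C1=O)[C@H](c1ccc(OCc4ccccc4)cc1)O3)[C@H](c1ccc(OCc3ccccc3)cc1)O2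
F4 | step 11 | [3,5-bis(benzyloxy)phenyl]zinc chloride | Cl[Zn]c1cc(OCc2ccccc2)cc(OCc2ccccc2)c1
F5 | step 4 | 7-(benzyloxy)-2-[4-(benzyloxy)phenyl]-4-oxo-3-(trifluoroacetyl)-3,4-dihydro-2H-chromen-5-yl trifluoromethanesulfonate (C2 as in 5) | O=C1C(C(=O)C(F)(F)F)[C@H](c2ccc(OCc3ccccc3)cc2)Oc2cc(OCc3ccccc3)cc(OS(=O)(=O)C(F)(F)F)c12
F6 | step 4 | 7-(benzyloxy)-2-[4-(benzyloxy)phenyl]-3-diazo-4-oxo-3,4-dihydro-2H-chromen-5-yl trifluoromethanesulfonate (C2 as in 5) | O=C1C(=[N+]=[N-])[C@H](c2ccc(OCc3ccccc3)cc2)Oc2cc(OCc3ccccc3)cc(OS(=O)(=O)C(F)(F)F)c12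
F7 | step 4 | methyl (2R,3S)-6-(benzyloxy)-2-[4-(benzyloxy)phenyl]-4-{[(trifluoromethyl)sulfonyl]oxy}-2,3-dihydro-1-benzofuran-3-carboxylate (cis) | FC(F)(F)S(=O)(=O)Oc1cc(OCc2ccccc2)cc2c1[C@H](C(=O)OC)[C@H](c1ccc(OCc3ccccc3)cc1)O2
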